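**Retrosynthetic overview**
1. Only the pyranone ring C is built; rings A and B are bought as benzenes. Ring C is opened by a Baker–Venkataraman disconnection (O1–C2 and C2–C3) into ring A ketone 29 and ring B acid 18, and protecting groups come off last.
2. The strategy rests on the end of the butyl chain on C5' of ring B: its C3 carbon, the only stereocentre, carries CH3 and CH2OH. That is the pattern left by CH3–Al addition across a terminal vinyl group followed by C–Al oxidation, so the chain comes from butenyl arene 11. The alkene of the C3' prenyl group is trisubstituted and does not insert.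
3. Arene 11 comes from 5-bromo-2-hydroxybenzaldehyde: the prenyl group by a dimethylpropargyl ether, semi-hydrogenation and Claisen shift; the chain by CHO → CH2Br → coupling with allylmagnesium bromide. Br is kept as the later carboxyl handle.
4. Ketone 29 comes from methyl 3,5-dihydroxy-4-methoxybenzoate (Baeyer–Villiger to the phenol, benzyl ether, ortho-lithiation and acylation, hydrogenolysis). Its only free OH is the oxygen that becomes O1, which fixes the 6-methoxy (not 8-methoxy) pattern.

Key step: step 8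

Remark: the (+)-antipode of bis(1-neomenthylindenyl)zirconium dichloride is assumed to give the (S)-2-methylalkan-1-ol, and the lipase is assumed to acylate the (S)-alcohol faster. Both senses should be confirmed on 13 (for example as Mosher esters) before material is carried on.

**Ring B**

Step 1
Reactants: 1 5-bromo-2-hydroxybenzaldehyde; 2 3-chloro-3-methylbut-1-yne
Product: 3 5-bromo-2-[(2-methylbut-3-yn-2-yl)oxy]benzaldehyde
Conditions: CuCl2·2H2O (1 mol %), DBU, MeCN, 0 °C → rt
Reagents that add atoms: none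
Why: Copper-catalysed O-alkylation of the phenoxide by the tertiary propargylic chloride (through a copper acetylide/allenylidene, so no SN2 at the tertiary carbon is needed) is a standard aryl dimethylpropargyl ether synthesis and tolerates CHO and C–Br.

Step 2
Reactants: 3 5-bromo-2-[(2-methylbut-3-yn-2-yl)oxy]benzaldehyde
Product: 4 5-bromo-2-[(2-methylbut-3-en-2-yl)oxy]benzaldehyde
Conditions: H2 (1 atm), Lindlar catalyst (Pd/CaCO3 poisoned with Pb(OAc)2), quinoline, EtOAc, rt
Reagents that add atoms: none
Why: Lindlar semi-hydrogenation should stop at the terminal alkene and leave the aldehyde and the aryl bromide untouched.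

Step 3
Reactants: 4 5-bromo-2-[(2-methylbut-3-en-2-yl)oxy]benzaldehyde
Product: 6 5-bromo-2-hydroxy-3-(3-methylbut-2-en-1-yl)benzaldehyde, via ortho-dienone 5 (not isolated)
Conditions: xylenes, 140 °C
Reagents that add atoms: none
Why: Aromatic Claisen rearrangement: the [3,3] shift of the 1,1-dimethylallyl ether can only go to the free ortho carbon (the other ortho carbon bears CHO, the para carbon Br) and transposes the allyl unit into a prenyl group before dienone 5 tautomerises.

Step 4
Reactants: 6 5-bromo-2-hydroxy-3-(3-methylbut-2-en-1-yl)benzaldehyde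
Product: 7 5-bromo-2-[(tert-butyldimethylsilyl)oxy]-3-(3-methylbut-2-en-1-yl)benzaldehyde
Conditions: TBSCl, imidazole, DMAP (cat.), DMF, rt
Reagents that add atoms: tert-butyldimethylsilyl chloride, CC(C)(C)[Si](C)(C)Cl
Why: Imidazole-promoted silylation of the phenol gives an aryl silyl ether that, flanked by two ortho substituents, should survive the Grignard and alane steps that follow.

Step 5
Reactants: 7 5-bromo-2-[(tert-butyldimethylsilyl)oxy]-3-(3-methylbut-2-en-1-yl)benzaldehyde
Product: 8 {5-bromo-2-[(tert-butyldimethylsilyl)oxy]-3-(3-methylbut-2-en-1-yl)phenyl}methanol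
Conditions: i-Bu2AlH, CH2Cl2, −78 °C; aq. Rochelle salt
Reagents that add atoms: none
Why: Hydride reduction of the aldehyde at low temperature gives an aluminium alkoxide that should not trigger O-to-O silyl migration from the neighbouring phenol oxygen.

Step 6
Reactants: 8 {5-bromo-2-[(tert-butyldimethylsilyl)oxy]-3-(3-methylbut-2-en-1-yl)phenyl}methanol
Product: 9 [4-bromo-2-(bromomethyl)-6-(3-methylbut-2-en-1-yl)phenoxy](tert-butyl)dimethylsilane
Conditions: CBr4, PPh3, CH2Cl2, 0 °C
Reagents that add atoms: carbon tetrabromide, BrC(Br)(Br)Br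
Why: The Appel reaction converts the benzylic alcohol into the bromide under neutral conditions, so neither the prenyl alkene nor the silyl ether meets acid.

Step 7
Reactants: 9 [4-bromo-2-(bromomethyl)-6-(3-methylbut-2-en-1-yl)phenoxy](tert-butyl)dimethylsilane; 10 allylmagnesium bromide
Product: 11 [4-bromo-2-(but-3-en-1-yl)-6-(3-methylbut-2-en-1-yl)phenoxy](tert-butyl)dimethylsilane
Conditions: Li2CuCl4 (2 mol %), THF, −20 → 0 °C
Reagents that add atoms: none
Why: Copper-catalysed Grignard cross-coupling at the benzylic bromide forms the ArCH2–CH2 bond, while the aryl bromide does not exchange or couple at this temperature.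

Step 8
Reactants: 11 [4-bromo-2-(but-3-en-1-yl)-6-(3-methylbut-2-en-1-yl)phenoxy](tert-butyl)dimethylsilane
Product: 13 (2S)-4-{5-bromo-2-[(tert-butyldimethylsilyl)oxy]-3-(3-methylbut-2-en-1-yl)phenyl}-2-methylbutan-1-ol, via alkyldimethylalane 12 (not isolated)
Conditions: AlMe3 (2.5 equiv), (+)-bis(1-neomenthylindenyl)zirconium dichloride (5 mol %), methylaluminoxane (MeAlO)n (1 equiv), CH2Cl2, 0 °C → rt; then O2 (1 atm), 0 °C → rt; aq. Rochelle salt
Reagents that add atoms: trimethylaluminium, C[Al](C)C; dioxygen, O=O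
Why: AlMe3 and the zirconocene dichloride, activated by methylaluminoxane, give a cationic chiral methylzirconocene whose Zr–CH3 bond adds across the vinyl group of 11 with CH3 going to the internal carbon and Zr to CH2; transmetalation to aluminium releases alane 12 and the catalyst, and O2 turns the primary C–Al bond into C–O, so the step makes the C–CH3 and C–O bonds of the chain end. The closest known reaction type is the zirconium-catalysed asymmetric carboalumination of unactivated 1-alkenes with oxidation to 2-methylalkan-1-ols. No ring is closed. The new stereocentre (S) is set by the catalyst alone, through the alkene face that the neomenthylindenyl ligands present to Zr–CH3, and because it is not the carbon that is oxidised the O2 step cannot erode it. The step needs selection between the two alkenes and between carbo- and hydrometalation: only the monosubstituted vinyl group inserts, the trisubstituted prenyl alkene, the aryl bromide and the doubly flanked aryl silyl ether are spectators, and CH2Cl2 with the bulky indenyl ligands should suppress β-hydride transfer. The enantiomeric purity reached here is raised at acetate 14 in step 9.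

Step 9
Reactants: 13 (2S)-4-{5-bromo-2-[(tert-butyldimethylsilyl)oxy]-3-(3-methylbut-2-en-1-yl)phenyl}-2-methylbutan-1-ol
Product: 14 (2S)-4-{5-bromo-2-[(tert-butyldimethylsilyl)oxy]-3-(3-methylbut-2-en-1-yl)phenyl}-2-methylbutyl acetate
Conditions: Burkholderia cepacia lipase (lipase PS), vinyl acetate, CH2Cl2, rt, stopped short of full conversion; chromatography
Reagents that add atoms: vinyl acetate, C=COC(C)=O
Why: Lipase-catalysed irreversible transesterification should acylate the major (S)-alcohol faster than its enantiomer, so the acetate separated from the residual alcohol is enantiomerically enriched.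

Step 10
Reactants: 14 (2S)-4-{5-bromo-2-[(tert-butyldimethylsilyl)oxy]-3-(3-methylbut-2-en-1-yl)phenyl}-2-methylbutyl acetate
Product: 15 4-bromo-2-[(3S)-4-hydroxy-3-methylbutyl]-6-(3-methylbut-2-en-1-yl)phenol
Conditions: KOH (4 equiv), MeOH–THF–H2O, 40 °C; aq. NH4Cl to pH 7
Reagents that add atoms: none
Why: Saponification of the acetate and base-mediated cleavage of the aryl silyl ether (attack at silicon with phenoxide as leaving group) are run together, so no selectivity between the two groups is needed; the stereocentre, the prenyl alkene and the aryl bromide are inert to base, and the neutral work-up avoids acid-promoted chroman formation.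

Step 11
Reactants: 15 4-bromo-2-[(3S)-4-hydroxy-3-methylbutyl]-6-(3-methylbut-2-en-1-yl)phenol
Product: 16 {4-bromo-2-[(3S)-4-[(tert-butyldimethylsilyl)oxy]-3-methylbutyl]-6-(3-methylbut-2-en-1-yl)phenoxy}(tert-butyl)dimethylsilane
Conditions: TBSCl (2.5 equiv), imidazole, DMAP (cat.), DMF, rt → 40 °C
Reagents that add atoms: tert-butyldimethylsilyl chloride, CC(C)(C)[Si](C)(C)Cl
Why: Imidazole-promoted silylation caps the primary alcohol and the phenol in one operation, masking both against the organolithium, carbodiimide and amide-base steps that follow.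

Step 12
Reactants: 16 {4-bromo-2-[(3S)-4-[(tert-butyldimethylsilyl)oxy]-3-methylbutyl]-6-(3-methylbut-2-en-1-yl)phenoxy}(tert-butyl)dimethylsilane
Product: 18 4-[(tert-butyldimethylsilyl)oxy]-3-{(3S)-4-[(tert-butyldimethylsilyl)oxy]-3-methylbutyl}-5-(3-methylbut-2-en-1-yl)benzoic acid, via aryllithium 17 (not isolated)
Conditions: n-BuLi, THF, −78 °C; CO2 (g); cold 0.5 M HCl to pH 4
Reagents that add atoms: carbon dioxide, O=C=O
Why: Bromine–lithium exchange at −78 °C is faster than any deprotonation, and carboxylation of the aryllithium gives the ring B acid with the carboxyl para to the silyloxy group.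

**Ring A**

Step 13
Reactants: 19 methyl 3,5-dihydroxy-4-methoxybenzoate
Product: 20 methyl 4-methoxy-3,5-bis(methoxymethoxy)benzoate
Conditions: MOMCl, i-Pr2NEt, CH2Cl2, 0 °C → rt
Reagents that add atoms: chloromethyl methyl ether, COCCl
Why: Acetal protection of both phenols gives groups that are stable to hydride, peracid, organolithium and amide base and that direct the later ortho-lithiation.

Step 14
Reactants: 20 methyl 4-methoxy-3,5-bis(methoxymethoxy)benzoate
Product: 21 [4-methoxy-3,5-bis(methoxymethoxy)phenyl]methanol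
Conditions: LiAlH4, THF, 0 °C
Reagents that add atoms: none
Why: Hydride reduction of the ester to the benzylic alcohol is routine and leaves the acetals alone.

Step 15
Reactants: 21 [4-methoxy-3,5-bis(methoxymethoxy)phenyl]methanol
Product: 22 4-methoxy-3,5-bis(methoxymethoxy)benzaldehyde
Conditions: MnO2, CH2Cl2, rt
Reagents that add atoms: none
Why: Manganese dioxide oxidises the electron-rich benzylic alcohol selectively to the aldehyde without over-oxidation.

Step 16
Reactants: 22 4-methoxy-3,5-bis(methoxymethoxy)benzaldehyde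
Product: 24 4-methoxy-3,5-bis(methoxymethoxy)phenol, via aryl formate 23 (not isolated)
Conditions: mCPBA, CH2Cl2, 0 °C → rt; then K2CO3, MeOH, rt
Reagents that add atoms: 3-chloroperbenzoic acid, O=C(OO)c1cccc(Cl)c1
Why: Baeyer–Villiger (Dakin-type) oxidation: the aryl group, made electron-rich by the para-methoxy group, migrates in preference to hydrogen, and methanolysis of the formate frees the phenol.

Step 17
Reactants: 24 4-methoxy-3,5-bis(methoxymethoxy)phenol
Product: 25 5-(benzyloxy)-2-methoxy-1,3-bis(methoxymethoxy)benzene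
Conditions: BnBr, K2CO3, DMF, rt
Reagents that add atoms: benzyl bromide, BrCc1ccccc1
Why: Williamson etherification marks the oxygen that will become O1 with a group removable by hydrogenolysis in the presence of the acetals.

Step 18
Reactants: 25 5-(benzyloxy)-2-methoxy-1,3-bis(methoxymethoxy)benzene; 26 N,2-dimethoxy-N-methylacetamide
Product: 28 1-[2-(benzyloxy)-5-methoxy-4,6-bis(methoxymethoxy)phenyl]-2-methoxyethan-1-one, via aryllithium 27 (not isolated)
Conditions: n-BuLi, THF, 0 °C; then 26, −78 → 0 °C; aq. NH4Cl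
Reagents that add atoms: none
Why: Directed ortho-metalation: the two ring CH positions are equivalent by symmetry and each lies between an acetal oxygen and the benzyloxy group, and acylation of the aryllithium by the Weinreb amide stops at the ketone through the chelated tetrahedral adduct.

Step 19
Reactants: 28 1-[2-(benzyloxy)-5-methoxy-4,6-bis(methoxymethoxy)phenyl]-2-methoxyethan-1-one
Product: 29 1-[2-hydroxy-5-methoxy-4,6-bis(methoxymethoxy)phenyl]-2-methoxyethan-1-one
Conditions: H2 (1 atm), 10 % Pd/C, EtOAc, rt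
Reagents that add atoms: none
Why: Hydrogenolysis removes only the benzyl ether (no alkene is present in this fragment), freeing the one phenol that is flanked by the ring CH and destined to become O1.

**Assembly and deprotection**

Step 20
Reactants: 29 1-[2-hydroxy-5-methoxy-4,6-bis(methoxymethoxy)phenyl]-2-methoxyethan-1-one; 18 4-[(tert-butyldimethylsilyl)oxy]-3-{(3S)-4-[(tert-butyldimethylsilyl)oxy]-3-methylbutyl}-5-(3-methylbut-2-en-1-yl)benzoic acid
Product: 30 4-methoxy-2-(methoxyacetyl)-3,5-bis(methoxymethoxy)phenyl 4-[(tert-butyldimethylsilyl)oxy]-3-{(3S)-4-[(tert-butyldimethylsilyl)oxy]-3-methylbutyl}-5-(3-methylbut-2-en-1-yl)benzoate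
Conditions: EDC·HCl, DMAP, CH2Cl2, rt
Reagents that add atoms: none
Why: Carbodiimide/DMAP (Steglich) esterification acylates the only free phenol under neutral conditions that spare the acetals and silyl ethers.

Step 21
Reactants: 30 4-methoxy-2-(methoxyacetyl)-3,5-bis(methoxymethoxy)phenyl 4-[(tert-butyldimethylsilyl)oxy]-3-{(3S)-4-[(tert-butyldimethylsilyl)oxy]-3-methylbutyl}-5-(3-methylbut-2-en-1-yl)benzoate
Product: 31 1-{4-[(tert-butyldimethylsilyl)oxy]-3-{(3S)-4-[(tert-butyldimethylsilyl)oxy]-3-methylbutyl}-5-(3-methylbut-2-en-1-yl)phenyl}-3-[2-hydroxy-5-methoxy-4,6-bis(methoxymethoxy)phenyl]-2-methoxypropane-1,3-dione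
Conditions: LiN(SiMe3)2 (3 equiv), THF, −78 → 0 °C; AcOH quench
Reagents that add atoms: none
Why: Baker–Venkataraman rearrangement: the methoxy-bearing ketone enolate attacks the neighbouring aryl ester intramolecularly and the acyl group moves from O to C, forming the C2–C3 bond (the CH(OMe) centre forms as a mixture and is erased in step 22).

Step 22
Reactants: 31 1-{4-[(tert-butyldimethylsilyl)oxy]-3-{(3S)-4-[(tert-butyldimethylsilyl)oxy]-3-methylbutyl}-5-(3-methylbut-2-en-1-yl)phenyl}-3-[2-hydroxy-5-methoxy-4,6-bis(methoxymethoxy)phenyl]-2-methoxypropane-1,3-dione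
Product: 33 2-{4-[(tert-butyldimethylsilyl)oxy]-3-{(3S)-4-[(tert-butyldimethylsilyl)oxy]-3-methylbutyl}-5-(3-methylbut-2-en-1-yl)phenyl}-3,6-dimethoxy-5,7-bis(methoxymethoxy)-4H-chromen-4-one, via cyclic hemiketal 32 (not isolated)
Conditions: camphorsulfonic acid (0.2 equiv), toluene, 4 Å molecular sieves, 50 °C
Reagents that add atoms: none
Why: Acid-catalysed cyclodehydration closes ring C through the only free phenol (6-exo-trig addition to the ring B ketone, then loss of water helped by the electron-rich aryl group), and anhydrous catalytic acid in a non-nucleophilic solvent should spare the acetal on the other ortho oxygen, so closure cannot leak to the 8-methoxy isomer.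

Step 23
Reactants: 33 2-{4-[(tert-butyldimethylsilyl)oxy]-3-{(3S)-4-[(tert-butyldimethylsilyl)oxy]-3-methylbutyl}-5-(3-methylbut-2-en-1-yl)phenyl}-3,6-dimethoxy-5,7-bis(methoxymethoxy)-4H-chromen-4-one
Product: 34 2-{4-[(tert-butyldimethylsilyl)oxy]-3-[(3S)-4-hydroxy-3-methylbutyl]-5-(3-methylbut-2-en-1-yl)phenyl}-5,7-dihydroxy-3,6-dimethoxy-4H-chromen-4-one
Conditions: 2 M HCl, MeOH–THF, 45 °C
Reagents that add atoms: none
Why: Acid solvolysis removes both acetals and the primary silyl ether, while the hindered aryl silyl ether should stay on and keep the 4'-oxygen capped, so the neighbouring prenyl group cannot cyclise to a chroman.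

Step 24
Reactants: 34 2-{4-[(tert-butyldimethylsilyl)oxy]-3-[(3S)-4-hydroxy-3-methylbutyl]-5-(3-methylbut-2-en-1-yl)phenyl}-5,7-dihydroxy-3,6-dimethoxy-4H-chromen-4-one
Product: 35 5,7-dihydroxy-2-{4-hydroxy-3-[(3S)-4-hydroxy-3-methylbutyl]-5-(3-methylbut-2-en-1-yl)phenyl}-3,6-dimethoxy-4H-chromen-4-one (CNP0156581.1)
Conditions: Bu4NF, AcOH (1:1), THF, 0 °C → rt
Reagents that add atoms: none
Why: Buffered fluoride cleaves the aryl silyl ether under near-neutral conditions that leave the prenyl alkene, the flavone and the stereocentre untouched.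

**Compound list**
1 | 5-bromo-2-hydroxybenzaldehyde | O=Cc1cc(Br)ccc1O | starting material
2 | 3-chloro-3-methylbut-1-yne | CC(C)(Cl)C#C | starting material
3 | 5-bromo-2-[(2-methylbut-3-yn-2-yl)oxy]benzaldehyde | O=Cc1cc(Br)ccc1OC(C)(C)C#C | intermediate
4 | 5-bromo-2-[(2-methylbut-3-en-2-yl)oxy]benzaldehyde | O=Cc1cc(Br)ccc1OC(C)(C)C=C | intermediate
5 | 3-bromo-5-(3-methylbut-2-en-1-yl)-6-oxocyclohexa-1,3-diene-1-carbaldehyde (ortho-dienone, not isolated) | O=CC1=CC(Br)=CC(CC=C(C)C)C1=O | intermediate
6 | 5-bromo-2-hydroxy-3-(3-methylbut-2-en-1-yl)benzaldehyde | O=Cc1cc(Br)cc(CC=C(C)C)c1O | intermediate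
7 | 5-bromo-2-[(tert-butyldimethylsilyl)oxy]-3-(3-methylbut-2-en-1-yl)benzaldehyde | O=Cc1cc(Br)cc(CC=C(C)C)c1O[Si](C)(C)C(C)(C)C | intermediate
8 | {5-bromo-2-[(tert-butyldimethylsilyl)oxy]-3-(3-methylbut-2-en-1-yl)phenyl}methanol | OCc1cc(Br)cc(CC=C(C)C)c1O[Si](C)(C)C(C)(C)C | intermediate
9 | [4-bromo-2-(bromomethyl)-6-(3-methylbut-2-en-1-yl)phenoxy](tert-butyl)dimethylsilane | BrCc1cc(Br)cc(CC=C(C)C)c1O[Si](C)(C)C(C)(C)C | intermediate
10 | allylmagnesium bromide | C=CC[Mg]Br | starting material
11 | [4-bromo-2-(but-3-en-1-yl)-6-(3-methylbut-2-en-1-yl)phenoxy](tert-butyl)dimethylsilane | C=CCCc1cc(Br)cc(CC=C(C)C)c1O[Si](C)(C)C(C)(C)C | intermediate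
12 | {(2S)-4-{5-bromo-2-[(tert-butyldimethylsilyl)oxy]-3-(3-methylbut-2-en-1-yl)phenyl}-2-methylbutyl}dimethylalane (not isolated) | CC(C)(C)[Si](C)(C)Oc1c(CC=C(C)C)cc(Br)cc1CC[C@H](C)C[Al](C)C | intermediate
13 | (2S)-4-{5-bromo-2-[(tert-butyldimethylsilyl)oxy]-3-(3-methylbut-2-en-1-yl)phenyl}-2-methylbutan-1-ol | CC(C)(C)[Si](C)(C)Oc1c(CC=C(C)C)cc(Br)cc1CC[C@H](C)CO | intermediate
14 | (2S)-4-{5-bromo-2-[(tert-butyldimethylsilyl)oxy]-3-(3-methylbut-2-en-1-yl)phenyl}-2-methylbutyl acetate | CC(C)(C)[Si](C)(C)Oc1c(CC=C(C)C)cc(Br)cc1CC[C@H](C)COC(C)=O | intermediate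
15 | 4-bromo-2-[(3S)-4-hydroxy-3-methylbutyl]-6-(3-methylbut-2-en-1-yl)phenol | CC(C)=CCc1cc(Br)cc(CC[C@H](C)CO)c1O | intermediate
16 | {4-bromo-2-[(3S)-4-[(tert-butyldimethylsilyl)oxy]-3-methylbutyl]-6-(3-methylbut-2-en-1-yl)phenoxy}(tert-butyl)dimethylsilane | CC(C)(C)[Si](C)(C)Oc1c(CC=C(C)C)cc(Br)cc1CC[C@H](C)CO[Si](C)(C)C(C)(C)C | intermediate
17 | {4-[(tert-butyldimethylsilyl)oxy]-3-{(3S)-4-[(tert-butyldimethylsilyl)oxy]-3-methylbutyl}-5-(3-methylbut-2-en-1-yl)phenyl}lithium (not isolated) | [Li]c1cc(CC=C(C)C)c(O[Si](C)(C)C(C)(C)C)c(CC[C@H](C)CO[Si](C)(C)C(C)(C)C)c1 | intermediate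
18 | 4-[(tert-butyldimethylsilyl)oxy]-3-{(3S)-4-[(tert-butyldimethylsilyl)oxy]-3-methylbutyl}-5-(3-methylbut-2-en-1-yl)benzoic acid | OC(=O)c1cc(CC=C(C)C)c(O[Si](C)(C)C(C)(C)C)c(CC[C@H](C)CO[Si](C)(C)C(C)(C)C)c1 | intermediate
19 | methyl 3,5-dihydroxy-4-methoxybenzoate | COC(=O)c1cc(O)c(OC)c(O)c1 | starting material
20 | methyl 4-methoxy-3,5-bis(methoxymethoxy)benzoate | COCOc1cc(C(=O)OC)cc(OCOC)c1OC | intermediate
21 | [4-methoxy-3,5-bis(methoxymethoxy)phenyl]methanol | COCOc1cc(CO)cc(OCOC)c1OC | intermediate
22 | 4-methoxy-3,5-bis(methoxymethoxy)benzaldehyde | COCOc1cc(C=O)cc(OCOC)c1OC | intermediate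
23 | 4-methoxy-3,5-bis(methoxymethoxy)phenyl formate (not isolated) | COCOc1cc(OC=O)cc(OCOC)c1OC | intermediate
24 | 4-methoxy-3,5-bis(methoxymethoxy)phenol | COCOc1cc(O)cc(OCOC)c1OC | intermediate
25 | 5-(benzyloxy)-2-methoxy-1,3-bis(methoxymethoxy)benzene | COCOc1cc(OCc2ccccc2)cc(OCOC)c1OC | intermediate
26 | N,2-dimethoxy-N-methylacetamide | COCC(=O)N(C)OC | starting material
27 | [2-(benzyloxy)-5-methoxy-4,6-bis(methoxymethoxy)phenyl]lithium (not isolated) | [Li]c1c(OCc2ccccc2)cc(OCOC)c(OC)c1OCOC | intermediate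
28 | 1-[2-(benzyloxy)-5-methoxy-4,6-bis(methoxymethoxy)phenyl]-2-methoxyethan-1-one | COCC(=O)c1c(OCc2ccccc2)cc(OCOC)c(OC)c1OCOC | intermediate
29 | 1-[2-hydroxy-5-methoxy-4,6-bis(methoxymethoxy)phenyl]-2-methoxyethan-1-one | COCC(=O)c1c(O)cc(OCOC)c(OC)c1OCOC | intermediate
30 | 4-methoxy-2-(methoxyacetyl)-3,5-bis(methoxymethoxy)phenyl 4-[(tert-butyldimethylsilyl)oxy]-3-{(3S)-4-[(tert-butyldimethylsilyl)oxy]-3-methylbutyl}-5-(3-methylbut-2-en-1-yl)benzoate | COCC(=O)c1c(OC(=O)c2cc(CC=C(C)C)c(O[Si](C)(C)C(C)(C)C)c(CC[C@H](C)CO[Si](C)(C)C(C)(C)C)c2)cc(OCOC)c(OC)c1OCOC | intermediate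
31 | 1-{4-[(tert-butyldimethylsilyl)oxy]-3-{(3S)-4-[(tert-butyldimethylsilyl)oxy]-3-methylbutyl}-5-(3-methylbut-2-en-1-yl)phenyl}-3-[2-hydroxy-5-methoxy-4,6-bis(methoxymethoxy)phenyl]-2-methoxypropane-1,3-dione (mixture at C2) | COC(C(=O)c1c(O)cc(OCOC)c(OC)c1OCOC)C(=O)c1cc(CC=C(C)C)c(O[Si](C)(C)C(C)(C)C)c(CC[C@H](C)CO[Si](C)(C)C(C)(C)C)c1 | intermediate
32 | 2-{4-[(tert-butyldimethylsilyl)oxy]-3-{(3S)-4-[(tert-butyldimethylsilyl)oxy]-3-methylbutyl}-5-(3-methylbut-2-en-1-yl)phenyl}-2-hydroxy-3,6-dimethoxy-5,7-bis(methoxymethoxy)-2,3-dihydro-4H-chromen-4-one (mixture at C2 and C3, not isolated) | COC1C(=O)c2c(OCOC)c(OC)c(OCOC)cc2OC1(O)c1cc(CC=C(C)C)c(O[Si](C)(C)C(C)(C)C)c(CC[C@H](C)CO[Si](C)(C)C(C)(C)C)c1 | intermediate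
33 | 2-{4-[(tert-butyldimethylsilyl)oxy]-3-{(3S)-4-[(tert-butyldimethylsilyl)oxy]-3-methylbutyl}-5-(3-methylbut-2-en-1-yl)phenyl}-3,6-dimethoxy-5,7-bis(methoxymethoxy)-4H-chromen-4-one | COc1c(OCOC)cc2oc(-c3cc(CC=C(C)C)c(O[Si](C)(C)C(C)(C)C)c(CC[C@H](C)CO[Si](C)(C)C(C)(C)C)c3)c(OC)c(=O)c2c1OCOC | intermediate
34 | 2-{4-[(tert-butyldimethylsilyl)oxy]-3-[(3S)-4-hydroxy-3-methylbutyl]-5-(3-methylbut-2-en-1-yl)phenyl}-5,7-dihydroxy-3,6-dimethoxy-4H-chromen-4-one | COc1c(O)cc2oc(-c3cc(CC=C(C)C)c(O[Si](C)(C)C(C)(C)C)c(CC[C@H](C)CO)c3)c(OC)c(=O)c2c1O | intermediate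
35 | 5,7-dihydroxy-2-{4-hydroxy-3-[(3S)-4-hydroxy-3-methylbutyl]-5-(3-methylbut-2-en-1-yl)phenyl}-3,6-dimethoxy-4H-chromen-4-one | COc1c(O)cc2oc(-c3cc(CC=C(C)C)c(O)c(CC[C@H](C)CO)c3)c(OC)c(=O)c2c1O | target

**Step count and risks**
Total: 24 steps. Longest linear sequence: 17 steps (steps 1–12, then 20–24); the ring A branch (steps 13–19) joins at step 20.

Steps most likely to fail:

1. Step 8. The zirconocene may discriminate the two faces of an unbranched 1-alkene only incompletely, β-hydride transfer may give the unbranched hydroalumination product, and the lipase upgrade is limited because the wanted enantiomer is the one that is acylated. The fallback sets out from benzylic bromide 9 and comes back at bis-silyl ether 16, with the stereocentre bought instead of made. Commercial (R)-3-bromo-2-methylpropan-1-ol (BrC[C@H](C)CO) is silylated (TBSCl, imidazole, CH2Cl2) to tert-butyl{[(2R)-3-bromo-2-methylpropyl]oxy}dimethylsilane F1. F1 is converted with Mg in THF into {(2R)-3-[(tert-butyldimethylsilyl)oxy]-2-methylpropyl}magnesium bromide F2. F2 is joined to 9 by copper-catalysed Grignard cross-coupling (Li2CuCl4, THF, −20 °C) at the benzylic bromide, the aryl bromide staying inert. The descriptor changes from R to S only because the priorities change; compounds 11 to 15 are bypassed.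

2. Step 22. If the hindered hemiketal dehydrates slowly, the acid may first strip the acetal from the oxygen ortho to the ketone; the ring can then reopen and close through that oxygen, leaking to the 8-methoxy isomer. The fallback sets out from ketone 29 and aryl bromide 16 and comes back at flavone 33, closing ring C before ring B is attached and without acid. Ketone 29 is heated with N,N-dimethylformamide dimethyl acetal to give 3-(dimethylamino)-1-[2-hydroxy-5-methoxy-4,6-bis(methoxymethoxy)phenyl]-2-methoxyprop-2-en-1-one F3. F3 closes by conjugate addition of its single free phenol and loss of dimethylamine (toluene, heat, or on silica) to 3,6-dimethoxy-5,7-bis(methoxymethoxy)-4H-chromen-4-one F4. The C2–H of F4, next to O1 and the 3-methoxy group, is zincated with TMPZnCl·LiCl to [3,6-dimethoxy-5,7-bis(methoxymethoxy)-4-oxo-4H-chromen-2-yl]zinc chloride F5. Negishi coupling of F5 with 16 (Pd(OAc)2, SPhos, THF, 50 °C) forms the C2–C1' bond. Acid 18, ester 30 and diketone 31 are then not needed.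

3. Step 18. Butyllithium may deprotonate the benzylic CH2 of the benzyl ether (leading to a Wittig-type shift) in competition with ring metalation, so conversion to the ketone may be incomplete. The fallback sets out from benzyl ether 25 and comes back at ketone 28. Compound 25 is brominated with N-bromosuccinimide (MeCN, 0 °C) at one of its two equivalent ring CH positions to give 1-(benzyloxy)-2-bromo-4-methoxy-3,5-bis(methoxymethoxy)benzene F6. Bromine–lithium exchange on F6 (n-BuLi, THF, −78 °C), faster than any deprotonation, gives the same aryllithium 27, which is acylated with 26 as in the main route.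

**Further compounds**
F1 | step 8 | tert-butyl{[(2R)-3-bromo-2-methylpropyl]oxy}dimethylsilane | BrC[C@H](C)CO[Si](C)(C)C(C)(C)C
F2 | step 8 | {(2R)-3-[(tert-butyldimethylsilyl)oxy]-2-methylpropyl}magnesium bromide | Br[Mg]C[C@H](C)CO[Si](C)(C)C(C)(C)C
F3 | step 22 | 3-(dimethylamino)-1-[2-hydroxy-5-methoxy-4,6-bis(methoxymethoxy)phenyl]-2-methoxyprop-2-en-1-one (alkene geometry not fixed) | CN(C)C=C(OC)C(=O)c1c(O)cc(OCOC)c(OC)c1OCOC
F4 | step 22 | 3,6-dimethoxy-5,7-bis(methoxymethoxy)-4H-chromen-4-one | COc1coc2cc(OCOC)c(OC)c(OCOC)c2c1=O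
F5 | step 22 | [3,6-dimethoxy-5,7-bis(methoxymethoxy)-4-oxo-4H-chromen-2-yl]zinc chloride | COc1c([Zn]Cl)oc2cc(OCOC)c(OC)c(OCOC)c2c1=O
F6 | step 18 | 1-(benzyloxy)-2-bromo-4-methoxy-3,5-bis(methoxymethoxy)benzene | Brc1c(OCc2ccccc2)cc(OCOC)c(OC)c1OCOC
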